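**Assumption:** cudraflavone C has no stereocentre and no E/Z element (the SMILES is achiral), so no enantiocontrol is needed. The only stereocentre in the route (C2 of diketone 12) is racemic and is destroyed in the last step.

## Retrosynthetic overview

1. Cudraflavone C ⇒ MOM-protected o-hydroxyaryl 2-prenyl-1,3-diketone 12; the pyranone C ring is closed last (O1–C2) together with global deprotection.
2. 12 ⇒ o-hydroxyaryl ketone 9 + B-ring acid 11 (C2–C3, acylation/Baker–Venkataraman).
3. 9 ⇒ aryl ester 8 by photo-Fries O→C acyl shift (C4–C4a, through a phenoxyl/acyl radical pair); the migrating acyl group already carries C4, C3 and the C3-prenyl chain.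
4. 8 ⇒ symmetric, para-blocked phenol 5 + acid 7; 5 and 11 both come from resorcinol bis-MOM ether 2 (C2 lithiation/prenylation then C5 borylation–oxidation; C4 bromination–carboxylation).
5. Rings A and B are both resorcinol; only ring C is built. The symmetry of 5 fixes 6-prenyl over 8-prenyl.

## Route

**Step 1**
Reactants: 1, resorcinol
Product: 2, 1,3-bis(methoxymethoxy)benzene
Conditions: MOMCl (2.5 eq), NaH, DMF, 0 °C → rt
Reagents that add atoms: chloromethyl methyl ether, COCCl
Why: Williamson-type O-alkylation (MOM protection); the MOM ethers later direct lithiation and survive organolithium, Ir and UV conditions.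

**Step 2**
Reactants: 2; 3, prenyl bromide (1-bromo-3-methylbut-2-ene)
Product: 4, 1,3-bis(methoxymethoxy)-2-(3-methylbut-2-en-1-yl)benzene
Conditions: n-BuLi, THF, 0 °C → rt; CuI (0.5 eq), −40 °C; then 3, −40 °C → rt
Reagents that add atoms: none (prenyl comes from 3)
Why: Directed ortho-metalation at C2, between the two cooperating OMOM groups, then copper-mediated SN2 allylation at the primary carbon gives the linear prenyl group.

**Step 3**
Reactants: 4
Product: 5, 3,5-bis(methoxymethoxy)-4-(3-methylbut-2-en-1-yl)phenol
Conditions: [Ir(OMe)(cod)]2 (1.5 mol%), dtbpy, B2pin2, THF, 65 °C; then 30% H2O2, aq NaOH, 0 °C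
Reagents that add atoms: hydrogen peroxide, OO
Why: Sterically controlled Ir-catalysed C–H borylation at C5, the only C–H not ortho to a substituent, then boronate oxidation (one pot); the trisubstituted alkene is a poor substrate for Ir/HBpin, and basic peroxide does not epoxidise it.

**Step 4**
Reactants: 6, acetic acid; 3, prenyl bromide
Product: 7, 5-methylhex-4-enoic acid
Conditions: LDA (2.2 eq), THF/DMPU, 0 → 40 °C; then 3, 0 °C → rt; H3O+
Reagents that add atoms: none
Why: Alkylation of the acetic acid dianion (carboxylic acid dianion alkylation) by SN2 at the primary allylic bromide.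

**Step 5**
Reactants: 5; 7
Product: 8, 3,5-bis(methoxymethoxy)-4-(3-methylbut-2-en-1-yl)phenyl 5-methylhex-4-enoate
Conditions: EDC·HCl, DMAP (cat.), CH2Cl2, rt
Reagents that add atoms: none
Why: Steglich esterification of the single free phenol under neutral conditions.

**Step 6 (key step)**
Reactants: 8
Product: 9, 1-[6-hydroxy-2,4-bis(methoxymethoxy)-3-(3-methylbut-2-en-1-yl)phenyl]-5-methylhex-4-en-1-one
Conditions: hν (254 nm, quartz), degassed cyclohexane (5 mM), rt, to about 80% conversion (recovered 5 recycled)
Reagents that add atoms: none
Why: Photo-Fries rearrangement: S1 homolysis of the ArO–C(O) bond gives a caged phenoxyl/acyl radical pair that recombines at the ortho carbon and tautomerises; the para site is blocked by prenyl and the two ortho sites are equivalent, so one ketone forms, and the neutral in-cage process leaves the MOM ethers and both non-absorbing prenyl alkenes intact.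

**Step 7**
Reactants: 2
Product: 10, 1-bromo-2,4-bis(methoxymethoxy)benzene
Conditions: NBS (1.0 eq), MeCN, 0 °C → rt
Reagents that add atoms: N-bromosuccinimide, O=C1CCC(=O)N1Br
Why: Electrophilic aromatic bromination at C4 (para to one OMOM, ortho to the other); C2 is flanked by two OMOM groups and is hindered.

**Step 8**
Reactants: 10
Product: 11, 2,4-bis(methoxymethoxy)benzoic acid
Conditions: n-BuLi, THF, −78 °C; CO2; then pH 4 buffer
Reagents that add atoms: carbon dioxide, O=C=O
Why: Bromine–lithium exchange and carboxylation of the aryllithium; the buffered workup keeps the MOM ethers.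

**Step 9**
Reactants: 9; 11
Product: 12, 1-[2,4-bis(methoxymethoxy)phenyl]-3-[6-hydroxy-2,4-bis(methoxymethoxy)-3-(3-methylbut-2-en-1-yl)phenyl]-2-(3-methylbut-2-en-1-yl)propane-1,3-dione (racemic at C2)
Conditions: 11, Ghosez reagent, CH2Cl2, 0 °C (acid chloride); then add to 9 + LiHMDS (3.3 eq), THF, −78 °C → rt
Reagents that add atoms: none
Why: One-pot acylation/Baker–Venkataraman: the phenoxide–enolate dianion is acylated at carbon directly, or at oxygen followed by base-induced O→C acyl transfer, and both paths give the same 1,3-diketone; the new C2 centre is racemic and is removed in step 10.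

**Step 10**
Reactants: 12
Product: 13, cudraflavone C, 2-(2,4-dihydroxyphenyl)-5,7-dihydroxy-3,6-bis(3-methylbut-2-en-1-yl)-4H-chromen-4-one
Conditions: TsOH·H2O (10 mol%), CH2Cl2, rt; then MeOH, 3 M HCl, 45 °C (one pot)
Reagents that add atoms: none
Why: Acid-catalysed cyclodehydration of the o-hydroxyaryl 1,3-diketone (flavone-forming stage of the Baker–Venkataraman synthesis) through the only free phenol gives the 6-prenyl flavone before any MOM is lost; acetal hydrolysis then removes the four MOM groups under mild conditions that spare the prenyl groups.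

## Compound list

1 | resorcinol | Oc1cccc(O)c1 | starting material
2 | 1,3-bis(methoxymethoxy)benzene | COCOc1cccc(OCOC)c1 | intermediate
3 | prenyl bromide | CC(C)=CCBr | starting material
4 | 1,3-bis(methoxymethoxy)-2-(3-methylbut-2-en-1-yl)benzene | COCOc1cccc(OCOC)c1CC=C(C)C | intermediate
5 | 3,5-bis(methoxymethoxy)-4-(3-methylbut-2-en-1-yl)phenol | COCOc1cc(O)cc(OCOC)c1CC=C(C)C | intermediate
6 | acetic acid | CC(=O)O | starting material
7 | 5-methylhex-4-enoic acid | CC(C)=CCCC(=O)O | intermediate
8 | 3,5-bis(methoxymethoxy)-4-(3-methylbut-2-en-1-yl)phenyl 5-methylhex-4-enoate | CC(C)=CCCC(=O)Oc1cc(OCOC)c(CC=C(C)C)c(OCOC)c1 | intermediate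
9 | 1-[6-hydroxy-2,4-bis(methoxymethoxy)-3-(3-methylbut-2-en-1-yl)phenyl]-5-methylhex-4-en-1-one | CC(C)=CCCC(=O)c1c(O)cc(OCOC)c(CC=C(C)C)c1OCOC | intermediate
10 | 1-bromo-2,4-bis(methoxymethoxy)benzene | COCOc1ccc(Br)c(OCOC)c1 | intermediate
11 | 2,4-bis(methoxymethoxy)benzoic acid | COCOc1ccc(C(=O)O)c(OCOC)c1 | intermediate
12 | 2-prenyl-1,3-diketone (racemic, name as in step 9) | COCOc1ccc(C(=O)C(CC=C(C)C)C(=O)c2c(O)cc(OCOC)c(CC=C(C)C)c2OCOC)c(OCOC)c1 | intermediate
13 | cudraflavone C | CC(C)=CCc1c(O)cc2oc(-c3ccc(O)cc3O)c(CC=C(C)C)c(=O)c2c1O | target

## Summary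

Total steps: 10.
Longest linear sequence: 7 (steps 1, 2, 3, 5, 6, 9, 10).

Steps most likely to fail, each with a fallback that changes the approach:

1. **Step 6 (photo-Fries).** Cage escape returns phenol 5, and the product acts as an inner filter, so the yield may be modest. Fallback: drop the O→C migration and C-acylate directly, either by chelation-controlled ortho-acylation of the bromomagnesium phenoxide of 5 with the acid chloride of 7, or by MgCl2/Et3N/paraformaldehyde ortho-formylation followed by 4-methylpent-3-enyl Grignard addition and oxidation.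
2. **Step 3 (Ir borylation with the prenyl alkene present).** Competing alkene hydroboration or vinylic borylation is possible. Fallback: reverse the order — borylate/oxidise 2 to 3,5-bis(methoxymethoxy)phenol, protect it as the TIPS ether, lithiate between the two OMOM groups, prenylate, then desilylate to 5.
3. **Step 10 (acidic end-game).** Acid may cyclise the 6-prenyl group onto a neighbouring phenol (chroman formation), or cleave the ortho MOM early and give some 8-prenyl isomer. Fallback: run the whole route with SEM ethers instead of MOM (same directing ability), isolate the protected flavone after catalytic-acid cyclodehydration, and deprotect with fluoride (TBAF/DMPU) so no strong acid touches the prenylated polyphenol.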